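## Retrosynthetic overview
1. Enone C=C: Claisen–Schmidt disconnection gives 4-hydroxyacetophenone and the (S)-4-methoxy-dihydrobenzofuran-5-carbaldehyde. The phenol of the aldehyde half is already tied up in the ring, so no protecting groups are needed.
2. O–CH3: leads back to the chelated 4-hydroxy-5-formyl dihydrobenzofuran.
3. Dihydrofuran C2–O bond (the only ring formed; both benzene rings are bought): 5-exo-tet opening, with inversion, of an (R)-prenyl epoxide. The epoxide comes from a phenol-directed, peptide-peracid-catalysed asymmetric epoxidation of 2,4-dihydroxy-3-prenylbenzaldehyde.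
4. Aryl–prenyl C–C bond: C3-selective C-prenylation of 2,4-dihydroxybenzaldehyde with prenyl bromide.

Assumption: the facial sense of the new step 2 cannot be known in advance. Catalyst P1 is Boc-Asp-Pro-Val-NH-CH(CH3)Ph (Asp and Pro of one configuration, Val and the amine of the other). The route is written for the peptide enantiomer that gives the (R)-epoxide, identified from the first analytical run.

## Route

Step 1
Reactants: 1 2,4-dihydroxybenzaldehyde; 2 prenyl bromide (1-bromo-3-methylbut-2-ene)
Product: 3 2,4-dihydroxy-3-(3-methylbut-2-en-1-yl)benzaldehyde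
Conditions: KOH (1.1 equiv), H2O, 0 °C → rt, 16 h; SiO2 separation from the 5-prenyl and O-prenyl isomers
Reagents that add atoms: none
Why: C-alkylation of an ambident resorcinol phenoxide (SN2 on the allylic bromide), in which water solvates the phenoxide oxygens by hydrogen bonding so that C3, flanked by both oxygens, is alkylated preferentially; this is a known, moderate-yielding (about 30–40 %) one-step entry that forms no stereocentre.

Step 2
Reactants: 3 2,4-dihydroxy-3-(3-methylbut-2-en-1-yl)benzaldehyde
Product: 5 (2S)-4-hydroxy-2-(2-hydroxypropan-2-yl)-2,3-dihydro-1-benzofuran-5-carbaldehyde, via (R)-prenyl epoxide 4 (not isolated)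
Conditions: P1 (10 mol %, whichever enantiomer leads to (R)-4), HOBt·H2O (10 mol %), DIC (1.5 equiv), 30 % aq H2O2 (2 equiv), PhMe, 4 °C, no amine base; aq Na2SO3 wash; then K2CO3 (0.3 equiv), MeOH, 0 °C → rt
Reagents that add atoms: hydrogen peroxide, OO
Why: Proposed new method: a phenol-directed aspartyl-peptide peracid epoxidation / 5-exo-tet cascade on a free ortho-prenylphenol. DIC/H2O2 converts the Asp side-chain CO2H of the β-turn peptide into a transient peracid. The only free and strongly acidic H-bond donor of 3 is the 4-OH (the 2-OH is locked on the CHO), and it docks on a backbone amide carbonyl of the turn. The rigid arene spacer leaves only two rotatable bonds, so one face of the electron-rich trisubstituted C=C meets the peracid in a butterfly transition state and gives (R)-4. Electrophilic O-transfer to the alkene outruns Baeyer–Villiger/Dakin attack on the chelated aldehyde because no base is present and the peracid stays at catalytic concentration. Any acylation of the acidic phenol by the activated Asp is reversed by perhydrolysis. After the peroxide is removed, the more acidic 4-OH is deprotonated selectively and opens the epoxide at the less hindered secondary carbon (Baldwin-favoured SN2, clean inversion, R → S), which closes the dihydrofuran and sets C2 as S. The closest known reaction types are aspartyl-peptide-catalysed epoxidation of allylic carbamates and allylic alcohols, and the racemic mCPBA epoxidation–cyclisation of o-prenylphenols.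

Step 3
Reactants: 5 (2S)-4-hydroxy-2-(2-hydroxypropan-2-yl)-2,3-dihydro-1-benzofuran-5-carbaldehyde
Product: 6 (2S)-2-(2-hydroxypropan-2-yl)-4-methoxy-2,3-dihydro-1-benzofuran-5-carbaldehyde
Conditions: MeI (1.5 equiv), K2CO3 (1.5 equiv), DMF, rt
Reagents that add atoms: iodomethane (MeI), CI
Why: Williamson ether synthesis, in which carbonate deprotonates only the chelated phenol and its phenoxide is methylated by SN2, while the tertiary alcohol, the aldehyde and the C2 ether stereocentre (no acidic hydrogen) are untouched.

Step 4
Reactants: 6 (2S)-2-(2-hydroxypropan-2-yl)-4-methoxy-2,3-dihydro-1-benzofuran-5-carbaldehyde; 7 4-hydroxyacetophenone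
Product: 8 (E)-1-(4-hydroxyphenyl)-3-[(2S)-2-(2-hydroxypropan-2-yl)-4-methoxy-2,3-dihydro-1-benzofuran-5-yl]prop-2-en-1-one (target)
Conditions: KOH (50 % aq, 5 equiv), EtOH, rt → 40 °C, 36 h; then 1 M HCl, 0 °C, to pH 5
Reagents that add atoms: none
Why: Claisen–Schmidt aldol condensation, in which the enolate of the ketone phenoxide adds to the non-enolisable aldehyde and E1cB dehydration gives the conjugated, thermodynamically favoured E-enone; 6 carries no free phenol and C2 has no acidic hydrogen, so no protecting groups are needed and no loss of ee is expected.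

## Compound list
1 | 2,4-dihydroxybenzaldehyde | O=Cc1ccc(O)cc1O | starting material
2 | prenyl bromide (1-bromo-3-methylbut-2-ene) | CC(C)=CCBr | starting material
3 | 2,4-dihydroxy-3-(3-methylbut-2-en-1-yl)benzaldehyde | O=Cc1ccc(O)c(CC=C(C)C)c1O | intermediate
4 | 3-{[(2R)-3,3-dimethyloxiran-2-yl]methyl}-2,4-dihydroxybenzaldehyde | O=Cc1ccc(O)c(C[C@H]2OC2(C)C)c1O | intermediate (not isolated)
5 | (2S)-4-hydroxy-2-(2-hydroxypropan-2-yl)-2,3-dihydro-1-benzofuran-5-carbaldehyde | Oc1c(C=O)ccc2c1C[C@@H](C(C)(C)O)O2 | intermediate
6 | (2S)-2-(2-hydroxypropan-2-yl)-4-methoxy-2,3-dihydro-1-benzofuran-5-carbaldehyde | COc1c(C=O)ccc2c1C[C@@H](C(C)(C)O)O2 | intermediate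
7 | 4-hydroxyacetophenone | CC(=O)c1ccc(O)cc1 | starting material
8 | (E)-1-(4-hydroxyphenyl)-3-[(2S)-2-(2-hydroxypropan-2-yl)-4-methoxy-2,3-dihydro-1-benzofuran-5-yl]prop-2-en-1-one | COc1c(/C=C/C(=O)c2ccc(O)cc2)ccc2c1C[C@@H](C(C)(C)O)O2 | target

## Step count and risks
Total step count: 4. Longest linear sequence: 4 (1 → 3 → 5 → 6 → 8).

**Risk 1, step 2 (the new step).**
- Possible failures:
  - insufficient ee from phenol docking alone;
  - Baeyer–Villiger/Dakin loss of the aldehyde;
  - 6-endo closure to the chromanol;
  - closure through the 2-OH.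
- The ee is read on 5 by chiral HPLC, and 5 is recrystallised if needed.
- The fallback uses known chemistry. It sets out from 3 and comes back at 6, so it also replaces step 3.
- Selective silylation of the non-chelated 4-OH (TIPSCl, imidazole, DMF) gives 2-hydroxy-3-(3-methylbut-2-en-1-yl)-4-[(triisopropylsilyl)oxy]benzaldehyde F1.
- Methylation of the chelated OH under neutral conditions (MeI, Ag2O, CH2Cl2) gives 2-methoxy-3-(3-methylbut-2-en-1-yl)-4-[(triisopropylsilyl)oxy]benzaldehyde F2.
- Shi epoxidation follows (D-fructose-derived ketone 30 mol %, Oxone, K2CO3, borate/EDTA buffer, MeCN–DMM, 0 °C). Its spiro transition state gives the R epoxide from R-CH=CMe2 olefins, here 3-{[(2R)-3,3-dimethyloxiran-2-yl]methyl}-2-methoxy-4-[(triisopropylsilyl)oxy]benzaldehyde F3.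
- TBAF (THF, 0 °C → rt) unmasks the phenoxide, which closes the ring 5-exo with inversion to give 6.

**Risk 2, step 1.**
- Possible failures: a low yield and a laborious separation of C3, C5 and O-prenyl products.
- The fallback sets out from 1 and comes back at 3. It replaces direct alkylation with a sigmatropic delivery of the prenyl group.
- Selective 4-O-alkylation with 3-chloro-3-methylbut-1-yne (K2CO3, KI, cat. CuI, acetone) gives 2-hydroxy-4-[(2-methylbut-3-yn-2-yl)oxy]benzaldehyde F4.
- Lindlar semi-hydrogenation (H2, Pd/CaCO3–Pb, quinoline, EtOAc) gives 2-hydroxy-4-[(2-methylbut-3-en-2-yl)oxy]benzaldehyde F5.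
- Aromatic Claisen rearrangement (N,N-diethylaniline, 130–150 °C) transfers the allyl unit with inversion to C3, the position favoured by bond fixation in the chelated ring, and gives 3.

**Risk 3, step 4.**
- Possible failures: sluggish condensation between the deactivated enolate of the ketone phenoxide and an electron-rich aldehyde, or Cannizzaro side reaction.
- The fallback sets out from 6 and comes back at 8. It replaces the aldol condensation with a base-free olefination.
- Commercial 2-bromo-4'-hydroxyacetophenone and PPh3 (toluene, rt → 60 °C) give [2-(4-hydroxyphenyl)-2-oxoethyl]triphenylphosphonium bromide F6.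
- Aqueous Na2CO3/CH2Cl2 gives the stabilised ylide 1-(4-hydroxyphenyl)-2-(triphenyl-λ5-phosphanylidene)ethan-1-one F7.
- Wittig reaction of F7 with 6 (toluene, reflux) gives the E-enone 8 directly.

## Further compounds
F1 | step 2 | 2-hydroxy-3-(3-methylbut-2-en-1-yl)-4-[(triisopropylsilyl)oxy]benzaldehyde | O=Cc1ccc(O[Si](C(C)C)(C(C)C)C(C)C)c(CC=C(C)C)c1O
F2 | step 2 | 2-methoxy-3-(3-methylbut-2-en-1-yl)-4-[(triisopropylsilyl)oxy]benzaldehyde | COc1c(C=O)ccc(O[Si](C(C)C)(C(C)C)C(C)C)c1CC=C(C)C
F3 | step 2 | 3-{[(2R)-3,3-dimethyloxiran-2-yl]methyl}-2-methoxy-4-[(triisopropylsilyl)oxy]benzaldehyde | COc1c(C=O)ccc(O[Si](C(C)C)(C(C)C)C(C)C)c1C[C@H]2OC2(C)C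
F4 | step 1 | 2-hydroxy-4-[(2-methylbut-3-yn-2-yl)oxy]benzaldehyde | O=Cc1ccc(OC(C)(C)C#C)cc1O
F5 | step 1 | 2-hydroxy-4-[(2-methylbut-3-en-2-yl)oxy]benzaldehyde | O=Cc1ccc(OC(C)(C)C=C)cc1O
F6 | step 4 | [2-(4-hydroxyphenyl)-2-oxoethyl]triphenylphosphonium bromide | [Br-].O=C(C[P+](c1ccccc1)(c1ccccc1)c1ccccc1)c1ccc(O)cc1
F7 | step 4 | 1-(4-hydroxyphenyl)-2-(triphenyl-λ5-phosphanylidene)ethan-1-one | O=C(C=P(c1ccccc1)(c1ccccc1)c1ccccc1)c1ccc(O)cc1
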